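The route rests on cutting both bonds of N4, to C5 and to the fully substituted C9a, the carbon shared by the pyrrolidine, the azepane and the cyclopentane. In the forward sense the C3 azide of a trans-hydrindanone adds to the C5 ketone and C9a shifts from carbon to nitrogen with loss of N2. One operation thus closes the pyrrolidine, expands the cyclohexanone to the azepanone and creates the aza-quaternary centre with retention. The precursor is a trans-fused bicyclic ketone whose quaternary α-carbon carries a three-carbon arm ending in the secondary azide next to lactone B; lactone A, its tertiary alcohol and the ethyl group are already in place.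

Key step: step 20

Labels: N4, C1–C3, C5–C9 and C9a as in the pyrrolo[1,2-a]azepine core; C10 (CH–Et), C11 (CH–O) and C12 (CH on C9a) in the cyclopentane; C13 = C(OH)Me of the fused lactone A; C1′ = oxygen-bearing CH of the side lactone B; "arm" = the C1–C3 chain on C9a.

Remark: no error was found in the target, the azido ketone or the lactam; the (R)-bromo ester is the enantiomer that maps onto the C-methyl centre of lactone B. The facial sense of the rhodium/(S)-BINAP alkenyl transfer in step 1 is assumed to be the one known for aryl and 1-alkenyl groups (3S ketone); if the internal alkenyl group behaves otherwise, (R)-BINAP is used.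

Step 1
Reactants: 1 cyclohex-2-en-1-one; 2 hex-3-yne; 3 3-[(tert-butyldimethylsilyl)oxy]propanal
Product: 6 trans-2-[1-hydroxy-3-(tert-butyldimethylsilyloxy)propyl]-3-[(E)-hex-3-en-3-yl]cyclohexan-1-one (3S; carbinol epimers), via alkenylzirconocene chloride 4 (not isolated), via zirconium enolate 5 (not isolated)
Conditions: 2, Cp2Zr(H)Cl, THF, rt; then 1, [Rh(cod)(MeCN)2]BF4 (5 mol %), (S)-BINAP (6 mol %), rt; then 3, 0 °C
Reagents that add atoms: none
Why: Hydrozirconation of the symmetrical alkyne gives the (E)-alkenylzirconocene, whose rhodium/BINAP-catalysed asymmetric 1,4-addition sets C9 by catalyst control and leaves a regiodefined zirconium enolate that is trapped in a tandem aldol addition anti to the new substituent, so only the future C9a is functionalised.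

Step 2
Reactants: 6 aldol adduct
Product: 8 (E)-2-[3-(tert-butyldimethylsilyloxy)propylidene]-3-[(E)-hex-3-en-3-yl]cyclohexan-1-one (C9 as in 6), via aldol mesylate 7 (not isolated)
Conditions: MsCl, Et3N, DMAP (cat.), CH2Cl2, 0 °C → rt
Reagents that add atoms: none
Why: Mesylation of the β-hydroxy ketone and E1cB elimination (aldol dehydration) should give the exocyclic enone under mild amine base, chosen to avoid migration of the double bond into the ring, which would erase C9.

Step 3
Reactants: 8 exocyclic enone; 9 allyl iodide
Product: 11 2-allyl-2-[3-(tert-butyldimethylsilyloxy)propyl]-3-[(E)-hex-3-en-3-yl]cyclohexan-1-one (allyl trans and silyloxypropyl cis to the hexenyl group), via lithium enolate 10 (not isolated)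
Conditions: LiBH(s-Bu)3, THF, −78 °C; then 9, DMPU, −78 → −20 °C
Reagents that add atoms: none
Why: Conjugate reduction of the s-cis enone gives the tetrasubstituted enolate regiospecifically (reductive alkylation of an enone), and allyl iodide attacks it anti to the C9 hexenyl group, which creates C9a with C12 trans and the arm cis to the C9 substituent.

Step 4
Reactants: 11 quaternary ketone
Product: 12 ethylene ketal (1,3-dioxolane) of 11
Conditions: TMSOCH2CH2OTMS, TMSOTf (cat.), CH2Cl2, −78 → 0 °C
Reagents that add atoms: 1,2-bis(trimethylsilyloxy)ethane, C[Si](C)(C)OCCO[Si](C)(C)C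
Why: Ketalisation with the bis-silyl glycol under silyl triflate catalysis should protect even this hindered ketone at low temperature without touching the silyl ether or the alkenes.

Step 5
Reactants: 12 ketal diene
Product: 13 trans-fused hexahydroindene with the C10=C11 double bond (ethyl on C10; C5 ketal; silyloxypropyl arm on C9a anti to C9–H)
Conditions: second-generation Grubbs catalyst (5 mol %), toluene, 80 °C
Reagents that add atoms: none
Why: Ring-closing metathesis joins the allyl terminus to the ethyl-bearing alkene carbon with loss of but-1-ene, and because the two arms are trans on the six-membered ring the cyclopentene is trans-fused without any stereocentre being touched.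

Step 6
Reactants: 13 hydrindene
Product: 15 C11 alcohol (C11–OH and C10–H syn on the face away from the arm), via C11 alkylborane 14 (not isolated)
Conditions: BH3·THF, THF, 0 °C → rt; then NaOH, H2O2, 0 °C
Reagents that add atoms: hydrogen peroxide, OO
Why: Hydroboration–oxidation places boron and then oxygen on the less substituted alkene carbon C11 by syn addition; both new centres are provisional, since C11 becomes a ketone and C10 is equilibrated in step 7.

Step 7
Reactants: 15 C11 alcohol
Product: 17 cyclopentanone with the C10 ethyl group trans to C8 (target configuration at C10), via C10-epimeric ketone 16 (not isolated)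
Conditions: Dess–Martin periodinane, NaHCO3, CH2Cl2, rt; then DBU (cat.), rt
Reagents that add atoms: none
Why: Dess–Martin oxidation gives the ketone, and base-mediated epimerisation through the enol moves the ethyl group to the thermodynamically preferred side, trans to C8 and away from the axial arm on C9a.

Step 8
Reactants: 17 cyclopentanone; 18 ethyl glyoxylate
Product: 21 C12 (ethoxycarbonyl)methylidene ketone (alkene geometry inconsequential), via lithium enolate 19 (not isolated), via aldol mesylate 20 (not isolated)
Conditions: LiN(i-Pr)2, THF, −78 °C; 18; then MsCl, Et3N, −78 → 0 °C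
Reagents that add atoms: none
Why: Kinetic deprotonation occurs at the methylene C12 and not at the methine C10, and aldol addition to the reactive glyoxylate followed by mesylation and E1cB elimination (aldol condensation) makes C12 trigonal so that its configuration can be set by hydrogen delivery.

Step 9
Reactants: 21 alkylidene keto ester
Product: 22 keto ester with C12–H on the face opposite the arm (acetate chain cis to the arm)
Conditions: H2 (1 atm), 10% Pd/C, EtOAc, rt
Reagents that add atoms: none
Why: Catalytic hydrogenation of the electron-poor trisubstituted alkene should add hydrogen to C12 from the open face opposite the angular arm, leaving the acetate chain on the arm's side as the cis lactone fusion requires.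

Step 10
Reactants: 22 keto ester
Product: 24 cis-fused γ-lactone (lactone A without C13 substituents), via hydroxy ester 23 (not isolated)
Conditions: NaBH4, MeOH, −20 → 0 °C; then AcOH to pH 5, rt
Reagents that add atoms: none
Why: Borohydride should attack the ketone from the face opposite the C12 acetate chain and the arm, giving the C11 alkoxide cis to the ester, which closes the lactone by transesterification (reduction–lactonisation).

Step 11
Reactants: 24 lactone
Product: 26 α-methylene lactone, via sodium formyl enolate 25 (not isolated)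
Conditions: NaH, HCO2Et, THF, 0 °C → rt; then (CH2O)n, THF, 60 °C
Reagents that add atoms: formaldehyde (as paraformaldehyde), C=O
Why: Claisen formylation followed by reaction of the formyl enolate with formaldehyde gives the α-methylene lactone by aldol addition, formyl transfer and loss of formate (deformylative methylenation), which avoids deprotonating a hindered α-position.

Step 12
Reactants: 26 α-methylene lactone
Product: 27 C13 tertiary alcohol (lactone A complete; hydroxyl exo and methyl endo; ketal and silyl ether intact)
Conditions: Mn(dpm)3 (10 mol %), PhSiH3, O2 (1 atm), i-PrOH/CH2Cl2, 0 °C → rt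
Reagents that add atoms: dioxygen, O=O
Why: Manganese-catalysed hydrogen-atom-transfer hydration (Mukaiyama hydration) adds a hydrogen atom to the methylene carbon and traps the tertiary α-lactone radical with dioxygen on the convex face, anti to C9a, so the hydroxyl ends up exo and the new methyl endo as in the target.

Step 13
Reactants: 27 protected core
Product: 28 keto diol (C5 ketone; primary C3 alcohol; tertiary C13 alcohol)
Conditions: 1 M HCl, THF, rt
Reagents that add atoms: water, O
Why: Aqueous acid hydrolyses the dioxolane and the primary silyl ether in one operation (acetal hydrolysis and desilylation), while the lactone and the tertiary alcohol are stable.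

Step 14
Reactants: 28 keto diol
Product: 29 keto aldehyde (C3 aldehyde)
Conditions: Dess–Martin periodinane, NaHCO3, CH2Cl2, 0 °C → rt
Reagents that add atoms: none
Why: Dess–Martin oxidation converts only the primary alcohol, since the tertiary alcohol cannot be oxidised, and the buffered neutral medium avoids aldol reactions of the keto aldehyde.

Step 15
Reactants: 29 keto aldehyde
Product: 30 (E)-vinyl iodide (arm = CH2CH2CH=CHI)
Conditions: CrCl2, CHI3, THF, 0 °C
Reagents that add atoms: iodoform, IC(I)I
Why: Takai olefination with the chromium carbenoid from iodoform homologates the aldehyde to the (E)-vinyl iodide and leaves the far less reactive ketone untouched.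

Step 16
Reactants: 30 vinyl iodide; 31 methyl (R)-3-bromo-2-methylpropanoate
Product: 33 (E)-alkene methyl ester (arm = CH2CH2CH=CHCH2CH(CH3)CO2Me), via alkylzinc bromide 32 (not isolated)
Conditions: 31, Zn, LiCl, THF, 50 °C; then 30, PdCl2(dppf) (5 mol %), THF, rt → 40 °C
Reagents that add atoms: none
Why: Zinc insertion gives a configurationally stable β-zincated ester, and Negishi cross-coupling joins it to the vinyl iodide with retention of the (E) geometry; the reagent tolerates ketone and lactone and brings the C-methyl centre of lactone B unchanged.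

Step 17
Reactants: 33 alkene ester
Product: 34 (R,R)-trans-epoxy ester
Conditions: D-fructose-derived ketone catalyst (30 mol %), KHSO5 (as 2KHSO5·KHSO4·K2SO4), K2CO3, Bu4NHSO4, MeCN/CH2(OMe)2/aq. buffer pH 10.5, 0 °C
Reagents that add atoms: potassium peroxymonosulfate, [K+].[O-]S(=O)(=O)OO
Why: Shi epoxidation epoxidises the trans-disubstituted alkene under catalyst control to the (R,R)-epoxide, the sense needed at C3 and C1′.

Step 18
Reactants: 34 epoxy ester
Product: 35 hydroxy bis-lactone (lactone B closed; C3 hydroxyl R and anti to the ring oxygen on C1′)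
Conditions: (+)-camphor-10-sulfonic acid (10 mol %), wet CH2Cl2, rt
Reagents that add atoms: water, O
Why: Acid-catalysed 5-exo opening of the epoxide by the ester carbonyl oxygen (epoxy ester lactonisation) inverts C1′ and, after hydrolysis of the oxocarbenium ion with loss of methanol, should give lactone B with the methyl group cis to the C1′ substituent.

Step 19
Reactants: 35 hydroxy bis-lactone
Product: 36 azido ketone (C3 azide S): the Schmidt precursor
Conditions: PPh3, DIAD, (PhO)2P(O)N3, THF, 0 °C → rt
Reagents that add atoms: diphenylphosphoryl azide, [N-]=[N+]=NP(=O)(Oc1ccccc1)Oc1ccccc1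
Why: Mitsunobu azidation displaces the activated secondary C3 hydroxyl by azide with inversion, setting the C3–N configuration of the target, while the tertiary alcohol is too hindered to react.

Step 20
Reactants: 36 azido ketone
Product: 38 lactam (C5 oxo derivative of the target), via azidohydrin 37 (not isolated)
Conditions: TiCl4 (3 equiv), CH2Cl2, 0 °C → rt; aq. NaHCO3
Reagents that add atoms: none
Why: Intramolecular Schmidt reaction: TiCl4 activates the C5 ketone, the azide nitrogen on C3 adds to it to give the six-membered azidohydrin 37 (a 6-exo-trig addition along the C9a–C1–C2–C3 tether), and the C5–C9a bond, antiperiplanar to the N–N2 bond in this fused ring, shifts to nitrogen as N2 leaves. The pyrrolidine (N4, C3, C2, C1, C9a) thus closes by contraction of the azidohydrin ring through the 1,2-shift that forms N4–C9a, and the azepanone arises by one-atom expansion of the cyclohexanone as N4 is inserted between C5 and C9a. The closest known reaction type is the Lewis-acid-promoted intramolecular Schmidt reaction of 2-(3-azidopropyl)cycloalkanones to fused bicyclic lactams, including cases where a quaternary α-carbon migrates. No new carbon stereocentre is formed: C9a migrates with retention, so the trans relationship set in steps 1–3 becomes the trans azepane–cyclopentane fusion, and C3 keeps the configuration from step 19. The selectivity needed is migration of C9a and not C6, which the three-carbon tether secures because only the tethered carbon can lie anti to the departing N2; the lactones and the tertiary alcohol should be inert to the Lewis acid at this temperature.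

Step 21
Reactants: 38 lactam
Product: 39 thiolactam (C5 thione)
Conditions: Lawesson's reagent (0.6 equiv), THF, 45 °C
Reagents that add atoms: Lawesson's reagent, COc1ccc(cc1)P1(=S)SP(=S)(S1)c1ccc(OC)cc1
Why: Thionation with Lawesson's reagent converts the tertiary lactam much faster than the two lactones, so only the amide carbonyl should become a thiocarbonyl.

Step 22
Reactants: 39 thiolactam
Product: 40 target (CNP0260919.2)
Conditions: Raney Ni (W-2), EtOH, rt
Reagents that add atoms: none
Why: Raney nickel desulfurisation reduces the thiolactam to the methylene amine under neutral conditions that leave both lactones and the tertiary alcohol intact.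

Compound list
1 | cyclohex-2-en-1-one | O=C1C=CCCC1 | starting material
2 | hex-3-yne | CCC#CCC | starting material
3 | 3-[(tert-butyldimethylsilyl)oxy]propanal | O=CCCO[Si](C)(C)C(C)(C)C | starting material
4 | chlorido[(E)-hex-3-en-3-yl]zirconocene | CC/C=C(\CC)[Zr](Cl)(C1C=CC=C1)C1C=CC=C1 | intermediate (not isolated)
5 | zirconocene chloride enolate of (S)-3-[(E)-hex-3-en-3-yl]cyclohexanone | CC/C=C(\CC)[C@H]1CCCC(O[Zr](Cl)(C2C=CC=C2)C2C=CC=C2)=C1 | intermediate (not isolated)
6 | trans-2-[1-hydroxy-3-(TBSO)propyl]-3-[(E)-hex-3-en-3-yl]cyclohexan-1-one, 3S, carbinol epimers | O=C1CCC[C@H](/C(CC)=C/CC)[C@H]1C(O)CCO[Si](C)(C)C(C)(C)C | intermediate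
7 | methanesulfonate of 6 | O=C1CCC[C@H](/C(CC)=C/CC)[C@H]1C(OS(C)(=O)=O)CCO[Si](C)(C)C(C)(C)C | intermediate (not isolated)
8 | (E)-2-[3-(TBSO)propylidene]-3-[(E)-hex-3-en-3-yl]cyclohexan-1-one, C9 as in 6 | O=C1CCC[C@H](/C(CC)=C/CC)/C1=C\CCO[Si](C)(C)C(C)(C)C | intermediate
9 | allyl iodide (3-iodoprop-1-ene) | C=CCI | starting material
10 | lithium enolate: lithium 2-[3-(TBSO)propyl]-3-[(E)-hex-3-en-3-yl]cyclohex-1-en-1-olate | [Li]OC1=C(CCCO[Si](C)(C)C(C)(C)C)[C@@H](/C(CC)=C/CC)CCC1 | intermediate (not isolated)
11 | 2-allyl-2-[3-(TBSO)propyl]-3-[(E)-hex-3-en-3-yl]cyclohexan-1-one, allyl trans and silyloxypropyl cis to hexenyl | C=CC[C@@]1(CCCO[Si](C)(C)C(C)(C)C)C(=O)CCC[C@@H]1/C(CC)=C/CC | intermediate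
12 | ethylene ketal of 11 | C=CC[C@@]1(CCCO[Si](C)(C)C(C)(C)C)C2(OCCO2)CCC[C@@H]1/C(CC)=C/CC | intermediate
13 | trans-fused hexahydroindene: C10=C11 alkene with ethyl on C10, C5 ketal, silyloxypropyl arm on C9a | CCC1=CC[C@@]3(CCCO[Si](C)(C)C(C)(C)C)C4(OCCO4)CCC[C@H]13 | intermediate
14 | C11 alkylborane from syn addition to 13 | CC[C@@H]1[C@@H](B)C[C@@]3(CCCO[Si](C)(C)C(C)(C)C)C4(OCCO4)CCC[C@H]13 | intermediate (not isolated)
15 | C11 alcohol, OH and C10–H syn, ethyl on the side of the arm | CC[C@@H]1[C@@H](O)C[C@@]3(CCCO[Si](C)(C)C(C)(C)C)C4(OCCO4)CCC[C@H]13 | intermediate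
16 | C11 ketone, C10 epimer (ethyl cis to the arm) | CC[C@@H]1C(=O)C[C@@]3(CCCO[Si](C)(C)C(C)(C)C)C4(OCCO4)CCC[C@H]13 | intermediate (not isolated)
17 | C11 ketone, ethyl trans to C8 (target configuration at C10) | CC[C@H]1C(=O)C[C@@]3(CCCO[Si](C)(C)C(C)(C)C)C4(OCCO4)CCC[C@H]13 | intermediate
18 | ethyl glyoxylate | CCOC(=O)C=O | starting material
19 | lithium C11–C12 enolate of 17 | CC[C@H]1C(O[Li])=C[C@@]3(CCCO[Si](C)(C)C(C)(C)C)C4(OCCO4)CCC[C@H]13 | intermediate (not isolated)
20 | C12 aldol mesylate (epimers at the two new centres) | CC[C@H]1C(=O)C(C(OS(C)(=O)=O)C(=O)OCC)[C@@]3(CCCO[Si](C)(C)C(C)(C)C)C4(OCCO4)CCC[C@H]13 | intermediate (not isolated)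
21 | C12 (ethoxycarbonyl)methylidene ketone (E/Z) | CC[C@H]1C(=O)C(=CC(=O)OCC)[C@@]3(CCCO[Si](C)(C)C(C)(C)C)C4(OCCO4)CCC[C@H]13 | intermediate
22 | keto ester, acetate chain on C12 cis to the arm | CC[C@H]1C(=O)[C@H](CC(=O)OCC)[C@@]3(CCCO[Si](C)(C)C(C)(C)C)C4(OCCO4)CCC[C@H]13 | intermediate
23 | C11 hydroxy ester, OH cis to the acetate chain | CC[C@H]1[C@H](O)[C@H](CC(=O)OCC)[C@@]3(CCCO[Si](C)(C)C(C)(C)C)C4(OCCO4)CCC[C@H]13 | intermediate (not isolated)
24 | cis-fused γ-lactone (lactone A, C13 unsubstituted) | CC[C@H]1[C@@H]2OC(=O)C[C@@H]2[C@@]3(CCCO[Si](C)(C)C(C)(C)C)C4(OCCO4)CCC[C@H]13 | intermediate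
25 | sodium enolate of the C13-formyl lactone | CC[C@H]1[C@@H]2OC(=O)C(=CO[Na])[C@@H]2[C@@]3(CCCO[Si](C)(C)C(C)(C)C)C4(OCCO4)CCC[C@H]13 | intermediate (not isolated)
26 | α-methylene lactone | CC[C@H]1[C@@H]2OC(=O)C(=C)[C@@H]2[C@@]3(CCCO[Si](C)(C)C(C)(C)C)C4(OCCO4)CCC[C@H]13 | intermediate
27 | C13 tertiary alcohol, lactone A complete, ketal and silyl ether intact | CC[C@H]1[C@@H]2OC(=O)[C@@](C)(O)[C@@H]2[C@@]3(CCCO[Si](C)(C)C(C)(C)C)C4(OCCO4)CCC[C@H]13 | intermediate
28 | keto diol | CC[C@H]1[C@@H]2OC(=O)[C@@](C)(O)[C@@H]2[C@@]3(CCCO)C(=O)CCC[C@H]13 | intermediate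
29 | keto aldehyde | CC[C@H]1[C@@H]2OC(=O)[C@@](C)(O)[C@@H]2[C@@]3(CCC=O)C(=O)CCC[C@H]13 | intermediate
30 | (E)-vinyl iodide | CC[C@H]1[C@@H]2OC(=O)[C@@](C)(O)[C@@H]2[C@@]3(CC/C=C/I)C(=O)CCC[C@H]13 | intermediate
31 | methyl (R)-3-bromo-2-methylpropanoate | BrC[C@H](C)C(=O)OC | starting material
32 | (R)-(3-methoxy-2-methyl-3-oxopropyl)zinc bromide | Br[Zn]C[C@H](C)C(=O)OC | intermediate (not isolated)
33 | (E)-alkene methyl ester | CC[C@H]1[C@@H]2OC(=O)[C@@](C)(O)[C@@H]2[C@@]3(CC/C=C/C[C@H](C)C(=O)OC)C(=O)CCC[C@H]13 | intermediate
34 | (R,R)-trans-epoxy ester | CC[C@H]1[C@@H]2OC(=O)[C@@](C)(O)[C@@H]2[C@@]3(CC[C@H]4O[C@@H]4C[C@H](C)C(=O)OC)C(=O)CCC[C@H]13 | intermediate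
35 | hydroxy bis-lactone, C3–OH (R) | CC[C@H]1[C@@H]2OC(=O)[C@@](C)(O)[C@@H]2[C@@]3(CC[C@H]([C@@H]4C[C@H](C)C(=O)O4)O)C(=O)CCC[C@H]13 | intermediate
36 | azido trans-hydrindanone carrying both lactones, C3–N3 (S) | CC[C@H]1[C@@H]2OC(=O)[C@@](C)(O)[C@@H]2[C@@]3(CC[C@@H]([C@@H]4C[C@H](C)C(=O)O4)N=[N+]=[N-])C(=O)CCC[C@H]13 | intermediate
37 | azidohydrin (titanium-bound; drawn as the N-diazonio alkoxide) | CC[C@H]1[C@@H]2OC(=O)[C@@](C)(O)[C@@H]2[C@]35CC[C@@H]([C@@H]4C[C@H](C)C(=O)O4)N([N+]#N)C5([O-])CCC[C@H]13 | intermediate (not isolated)
38 | C5 lactam of the target | CC[C@H]1[C@@H]2OC(=O)[C@@](C)(O)[C@@H]2[C@@]23CC[C@@H]([C@@H]4C[C@H](C)C(=O)O4)N2C(=O)CCC[C@H]13 | intermediate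
39 | C5 thiolactam | CC[C@H]1[C@@H]2OC(=O)[C@@](C)(O)[C@@H]2[C@@]23CC[C@@H]([C@@H]4C[C@H](C)C(=O)O4)N2C(=S)CCC[C@H]13 | intermediate
40 | CNP0260919.2 | CC[C@H]1[C@@H]2OC(=O)[C@@](C)(O)[C@@H]2[C@@]23CC[C@@H]([C@@H]4C[C@H](C)C(=O)O4)N2CCCC[C@H]13 | target

Total steps: 22. Longest linear sequence: 22 steps (1 → 40); the bromo ester 31 enters in step 16 without steps of its own.

Steps most likely to fail

Step 1. The zirconium enolate may be protonated or may equilibrate before it adds to the enolisable aldehyde, or alkenyl transfer from the hindered internal alkenylzirconocene may stall; either way the regiocontrol at the future C9a is lost. Fallback: separate the two events and enforce regiochemistry with a blocking group. Setting out from 1 and 4, the rhodium/(S)-BINAP-catalysed 1,4-addition alone, with aqueous work-up, should give (S)-3-[(E)-hex-3-en-3-yl]cyclohexan-1-one F1. Claisen formylation (HCO2Et, NaOMe) at the less hindered α-carbon gives the 6-hydroxymethylene ketone F2, which butane-1-thiol/TsOH converts to the 6-[(butylsulfanyl)methylene] ketone F3. The only enolisable position is then the future C9a. It is alkylated with 3-iodopropyl tert-butyldimethylsilyl ether (KOt-Bu) to the trans monoalkyl ketone F4 and then with 9 to the quaternary ketone F5, the allyl group entering anti to the hexenyl group. Hydrolytic removal of the blocking group (aq. KOH, diethylene glycol, heat; re-silylation if the silyl ether is lost) comes back to the route at 11.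

Step 3. 1,2-Reduction of the enone may compete with conjugate reduction, or the boron-complexed enolate may alkylate sluggishly at the congested carbon. Fallback: from 8, rhodium-catalysed conjugate hydrosilylation (RhCl(PPh3)3, Et3SiH) should give the isolable triethylsilyl enol ether F6 with the tetrasubstituted double bond fixed between C5 and C9a. Cleavage with MeLi regenerates the boron-free lithium enolate 10, which is allylated with 9 to come back at 11.

Step 20. Addition of the hindered, β-oxygenated secondary azide to the congested C5 carbonyl may be slow, C6 may migrate in place of C9a (bridged lactam), or the Lewis acid may degrade the substrate. Fallback: nitrogen insertion by the photochemical oxaziridine-to-lactam rearrangement. From 36, Staudinger reduction and intramolecular aza-Wittig condensation (PPh3, toluene, heat) should give the six-membered cyclic imine F7. Oxidation with 3-chloroperbenzoic acid gives the fused oxaziridine F8, and irradiation at 254 nm induces the shift of C9a from C5 to nitrogen with retention, coming back to the route at lactam 38.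

Further compounds
F1 | step 1 | (S)-3-[(E)-hex-3-en-3-yl]cyclohexan-1-one | O=C1CCC[C@H](/C(CC)=C/CC)C1
F2 | step 1 | 6-(hydroxymethylene) derivative of F1 | O=C1C(=CO)CC[C@H](/C(CC)=C/CC)C1
F3 | step 1 | 6-[(butylsulfanyl)methylene] derivative of F1 | O=C1C(=CSCCCC)CC[C@H](/C(CC)=C/CC)C1
F4 | step 1 | 2-[3-(TBSO)propyl] derivative of F3, trans to the hexenyl group | O=C1C(=CSCCCC)CC[C@H](/C(CC)=C/CC)[C@H]1CCCO[Si](C)(C)C(C)(C)C
F5 | step 1 | 2-allyl-2-[3-(TBSO)propyl] derivative of F3, allyl trans to the hexenyl group | O=C1C(=CSCCCC)CC[C@H](/C(CC)=C/CC)[C@]1(CC=C)CCCO[Si](C)(C)C(C)(C)C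
F6 | step 3 | triethylsilyl enol ether of the conjugate-reduced ketone | CC[Si](CC)(CC)OC1=C(CCCO[Si](C)(C)C(C)(C)C)[C@@H](/C(CC)=C/CC)CCC1
F7 | step 20 | cyclic imine (N4=C5) from 36 | CC[C@H]1[C@@H]2OC(=O)[C@@](C)(O)[C@@H]2[C@]35CC[C@@H]([C@@H]4C[C@H](C)C(=O)O4)N=C5CCC[C@H]13
F8 | step 20 | fused oxaziridine (N4–O–C5) | CC[C@H]1[C@@H]2OC(=O)[C@@](C)(O)[C@@H]2[C@]35CC[C@@H]([C@@H]4C[C@H](C)C(=O)O4)N6OC56CCC[C@H]13
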